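**Retrosynthetic overview** (target numbering: C1 = angelate carbinol, C2H2, C3H=C4(Me), C5–C7, C8(Me)2, C9 = acetate carbinol, C10H=C11(Me))
1. Target 26 ⇒ diol 22 by two acylations (angelate at the less hindered C1–OH, then acetate at the neopentylic C9–OH).
2. Key disconnection C1–C2: the eleven-membered carbocycle of 22 arises by a one-atom ring expansion ([2,3]-Wittig) from the ten-membered oxacycle 19, whose ring oxygen bridges C1 and C4 and whose C4 carries the exocyclic vinyl group C3=C2. The enabling feature is that C1 is a carbinol carbon allylic to C10=C11 and homoallylic to C3=C4(Me) (C1–C2H2–C3H=C4).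
3. 19 ⇒ acyclic iodo-aldehyde 15 by Nozaki–Hiyama–Kishi closure of C9–C10, followed by oxidation and CBS reduction to fix C9.
4. 15 ⇒ (S)-linalool 5 (C4 stereocentre, vinyl, C5–C7) + (Z)-iodoallyl bromide 4 (C1, C10, C11; from propargyl alcohol 1) + isobutyronitrile 11 (C8, C9).
5. Ring order: ten-membered 1-oxacyclodecene first (step 8), eleven-membered carbocycle second (step 11); no other ring.

Key step: step 11

Assumption: (S)-(+)-linalool of high enantiomeric purity is taken as a purchasable chiral-pool compound; its C4 stereocentre is consumed in step 11, so its optical purity sets that of C1.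

**Step 1**
Reactants: 1 prop-2-yn-1-ol (propargyl alcohol)
Product: 3 (Z)-3-iodo-2-methylprop-2-en-1-ol, via alkenylmagnesium alkoxide 2 (not isolated)
Conditions: MeMgBr (3 equiv), CuI (10 mol %), THF, −10 °C → rt; then I2, −10 °C; aqueous work-up
Reagents that add atoms: methylmagnesium bromide (C[Mg]Br); iodine (II)
Why: Cu-catalysed anti-carbomagnesiation of the propargylic magnesium alkoxide puts the methyl group on C2 and magnesium on C3 cis to CH2O in a five-membered chelate, and iodinolysis with retention gives the (Z)-iodide whose geometry becomes the cis C10=C11 bond.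

**Step 2**
Reactants: 3 (Z)-3-iodo-2-methylprop-2-en-1-ol
Product: 4 (Z)-3-bromo-1-iodo-2-methylprop-1-ene
Conditions: CBr4, PPh3, CH2Cl2, 0 °C
Reagents that add atoms: carbon tetrabromide (BrC(Br)(Br)Br)
Why: Appel bromination is an SN2 displacement at the primary allylic carbon and leaves the olefin geometry and the vinyl iodide untouched.

**Step 3**
Reactants: 5 (S)-(+)-linalool [(3S)-3,7-dimethylocta-1,6-dien-3-ol]; 4 (Z)-3-bromo-1-iodo-2-methylprop-1-ene
Product: 7 (3S)-3-{[(Z)-3-iodo-2-methylprop-2-en-1-yl]oxy}-3,7-dimethylocta-1,6-diene, via sodium (S)-linaloolate 6 (not isolated)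
Conditions: NaH, THF/DMF, 0 °C; then 4, 0 °C → rt
Reagents that add atoms: none
Why: Williamson etherification of the tertiary alkoxide with an unhindered primary allylic bromide (no β-hydrogen for elimination) keeps the C–O bond of linalool, so the C4 configuration is carried over unchanged.

**Step 4**
Reactants: 7 linalyl iodoallyl ether
Product: 9 (4S)-4-{[(Z)-3-iodo-2-methylprop-2-en-1-yl]oxy}-4-methylhex-5-en-1-ol, via ozonide 8 (not isolated)
Conditions: O3 (1 equiv, Sudan Red 7B end-point), CH2Cl2, −78 °C; then NaBH4, MeOH, −78 °C → rt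
Reagents that add atoms: ozone ([O-][O+]=O)
Why: Chemoselective ozonolysis with reductive work-up cleaves only the electron-rich trialkyl olefin, since the vinyl iodide and the vinyl group on the quaternary ether carbon should react far more slowly.

**Step 5**
Reactants: 9 primary alcohol
Product: 10 (3S)-6-iodo-3-{[(Z)-3-iodo-2-methylprop-2-en-1-yl]oxy}-3-methylhex-1-ene
Conditions: I2, PPh3, imidazole, CH2Cl2, 0 °C → rt
Reagents that add atoms: iodine (II)
Why: Appel-type iodination converts the only hydroxyl group into a primary iodide under neutral conditions that spare the tertiary allylic ether.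

**Step 6**
Reactants: 10 primary iodide; 11 isobutyronitrile (2-methylpropanenitrile)
Product: 13 (6S)-6-{[(Z)-3-iodo-2-methylprop-2-en-1-yl]oxy}-2,2,6-trimethyloct-7-enenitrile, via 2-lithio-2-methylpropanenitrile 12 (not isolated)
Conditions: 11, LDA, THF, −78 °C; then 10, −78 → 0 °C
Reagents that add atoms: none
Why: SN2 alkylation of the α-lithionitrile with the primary alkyl iodide builds the quaternary C8 with its two methyl groups, and the alkenyl iodide is inert to this soft, non-exchanging carbanion.

**Step 7**
Reactants: 13 nitrile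
Product: 15 (6S)-6-{[(Z)-3-iodo-2-methylprop-2-en-1-yl]oxy}-2,2,6-trimethyloct-7-enal, via N-aluminoimine 14 (not isolated)
Conditions: DIBAL-H, CH2Cl2, −78 °C; then aq. Rochelle salt, rt
Reagents that add atoms: water (O)
Why: DIBAL-H half-reduction stops at the N-aluminoimine, whose hydrolysis gives the aldehyde C9, and the quaternary α-carbon rules out enolisation or aldol reactions.

**Step 8**
Reactants: 15 iodo-aldehyde
Product: 17 (3Z,10S)-10-ethenyl-3,6,6,10-tetramethyl-1-oxacyclodec-3-en-5-ol (mixture of C5 epimers; C5 = target C9), via alkenylchromium(III) species 16 (not isolated)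
Conditions: CrCl2 (excess), NiCl2 (cat.), DMSO, rt, slow addition at high dilution; aqueous work-up
Reagents that add atoms: none
Why: The intramolecular Nozaki–Hiyama–Kishi alkenyl–aldehyde coupling is chemoselective, keeps the Z geometry of the alkenyl iodide and has precedent for closing nine- and ten-membered cyclic ethers; the C9 configuration is not controlled here and is set in steps 9 and 10.

**Step 9**
Reactants: 17 ten-membered allylic alcohol (epimer mixture)
Product: 18 (3Z,10S)-10-ethenyl-3,6,6,10-tetramethyl-1-oxacyclodec-3-en-5-one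
Conditions: Dess–Martin periodinane, CH2Cl2, rt
Reagents that add atoms: none
Why: Dess–Martin oxidation converts both C9 epimers into one enone, which cannot enolise towards the quaternary C8.

**Step 10**
Reactants: 18 ten-membered enone
Product: 19 (3Z,5R,10S)-10-ethenyl-3,6,6,10-tetramethyl-1-oxacyclodec-3-en-5-ol (target numbering: 4S,9R)
Conditions: (S)-2-methyl-CBS-oxazaborolidine (20 mol %), catecholborane, toluene, −78 °C; aq. NaOH work-up
Reagents that add atoms: none
Why: Corey–Bakshi–Shibata reduction under reagent control, with the quaternary C8 as the large and the alkenyl CH as the small substituent (as for tert-alkyl ketones), should deliver hydride to the face that gives 9R, and catecholborane at −78 °C does not hydroborate the olefins.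

**Step 11**
Reactants: 19 (4S,9R)-hydroxy oxacycle
Product: 22 (1R,2Z,4S,6E)-3,7,11,11-tetramethylcycloundeca-2,6-diene-1,4-diol (target numbering: 1S,9R-diol with 3E and 10Z olefins), via allyl anion alkoxide 20 (not isolated), via dilithium dialkoxide 21 (not isolated)
Conditions: n-BuLi (2.5 equiv), THF, −78 → −20 °C; then H2O
Reagents that add atoms: none
Why: Proposed new method: the first equivalent of base makes the C9 lithium alkoxide (which blocks C9–H removal and 1,4-elimination), the second removes a C1 proton (α to the ring oxygen and allylic to C10=C11; C4 has no hydrogen), and the α-oxyallyl anion 20 undergoes a suprafacial [2,3]-sigmatropic (Wittig) shift through the five-membered array C1–O–C4–C3=C2, forming C1–C2 and breaking O–C4, so that the ring oxygen leaves the ring as the C1 alkoxide while the exocyclic vinyl carbons C2 and C3 enter it (ten-membered oxacycle → eleven-membered carbocycle). The closest known reaction types are the [2,3]-Wittig rearrangement of open-chain bis-allylic ethers, including tertiary linalyl-type ethers, and the ring-contracting [2,3]-Wittig rearrangement of macrocyclic diallyl ethers; new is only the topology, in which the migrating allyl unit is exocyclic so that the ring grows by one atom. The carbocycle is closed by SN2′-type attack of C1 on the vinyl terminus C2 inside a 12-oxabicyclo[7.2.1] transition state in which the seven-atom bridge C5–C11 stays intact. The new C1 stereocentre is controlled by C4 (self-immolative chirality transfer): the seven-atom tether can span the envelope only in a cis-bridged manner, which delivers C2 to one face of C1 and gives 1S from the 4S ether whichever olefin geometry results, while C9 is not touched. The step needs E geometry at the new C3=C4 bond: this is expected because the ring bond C4–C5 can stay anti to O–C1 (pseudo-equatorial) in the open conformer, whereas the Z pathway must fold C5 under the allyl anion with a syn-pentane-like arrangement about the ether oxygen; this preference is a conformational argument and is the main uncertainty. The cis C10=C11 bond is preserved because a trans allyl anion is not accessible within the ten-membered ring, and low temperature disfavours the [1,2]-shift.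

**Step 12**
Reactants: 22 diol; 23 angelic acid [(Z)-2-methylbut-2-enoic acid]
Product: 25 (1S,2Z,4R,9E)-4-hydroxy-2,5,5,9-tetramethylcycloundeca-2,9-dien-1-yl (2Z)-2-methylbut-2-enoate (C1 mono-angelate), via mixed anhydride 24 (not isolated)
Conditions: 23, 2,4,6-trichlorobenzoyl chloride, Et3N, toluene, rt; then 22, 75 °C (no DMAP)
Reagents that add atoms: none
Why: Yamaguchi-type mixed-anhydride esterification without a nucleophilic catalyst avoids angelate-to-tiglate isomerisation, and the bulky acyl donor should acylate the C1 hydroxyl (retention) much faster than the neopentylic C9 hydroxyl next to the quaternary C8.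

**Step 13**
Reactants: 25 C1 mono-angelate
Product: 26 (1S,2Z,4R,9E)-4-(acetyloxy)-2,5,5,9-tetramethylcycloundeca-2,9-dien-1-yl (2Z)-2-methylbut-2-enoate (target)
Conditions: Ac2O, pyridine, DMAP (cat.), CH2Cl2, 0 °C → rt
Reagents that add atoms: acetic anhydride (CC(=O)OC(C)=O)
Why: DMAP-catalysed acetylation of the remaining hindered secondary alcohol proceeds with retention at C9 under conditions mild enough to leave the angelate geometry intact.

**Compound list**
1 | prop-2-yn-1-ol (propargyl alcohol) | C#CCO | starting material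
2 | bromomagnesium (Z)-3-(bromomagnesio)-2-methylprop-2-en-1-olate | Br[Mg]OC/C(C)=C\[Mg]Br | intermediate (not isolated)
3 | (Z)-3-iodo-2-methylprop-2-en-1-ol | OC/C(C)=C\I | intermediate
4 | (Z)-3-bromo-1-iodo-2-methylprop-1-ene | BrC/C(C)=C\I | intermediate
5 | (S)-(+)-linalool, (3S)-3,7-dimethylocta-1,6-dien-3-ol | C=C[C@@](C)(O)CCC=C(C)C | starting material
6 | sodium (S)-linaloolate | C=C[C@@](C)([O-])CCC=C(C)C.[Na+] | intermediate (not isolated)
7 | (3S)-3-{[(Z)-3-iodo-2-methylprop-2-en-1-yl]oxy}-3,7-dimethylocta-1,6-diene | C=C[C@@](C)(OC/C(C)=C\I)CCC=C(C)C | intermediate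
8 | 1,2,4-trioxolane (ozonide) of the 6,7-olefin of 7 | C=C[C@@](C)(OC/C(C)=C\I)CCCC1OOC(C)(C)O1 | intermediate (not isolated)
9 | (4S)-4-{[(Z)-3-iodo-2-methylprop-2-en-1-yl]oxy}-4-methylhex-5-en-1-ol | C=C[C@@](C)(OC/C(C)=C\I)CCCO | intermediate
10 | (3S)-6-iodo-3-{[(Z)-3-iodo-2-methylprop-2-en-1-yl]oxy}-3-methylhex-1-ene | C=C[C@@](C)(OC/C(C)=C\I)CCCI | intermediate
11 | isobutyronitrile (2-methylpropanenitrile) | CC(C)C#N | starting material
12 | 2-lithio-2-methylpropanenitrile | [Li]C(C)(C)C#N | intermediate (not isolated)
13 | (6S)-6-{[(Z)-3-iodo-2-methylprop-2-en-1-yl]oxy}-2,2,6-trimethyloct-7-enenitrile | C=C[C@@](C)(OC/C(C)=C\I)CCCC(C)(C)C#N | intermediate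
14 | N-(diisobutylaluminio)imine of 15 | C=C[C@@](C)(OC/C(C)=C\I)CCCC(C)(C)C=N[Al](CC(C)C)CC(C)C | intermediate (not isolated)
15 | (6S)-6-{[(Z)-3-iodo-2-methylprop-2-en-1-yl]oxy}-2,2,6-trimethyloct-7-enal | C=C[C@@](C)(OC/C(C)=C\I)CCCC(C)(C)C=O | intermediate
16 | alkenylchromium(III) dichloride derived from 15 | C=C[C@@](C)(OC/C(C)=C\[Cr](Cl)Cl)CCCC(C)(C)C=O | intermediate (not isolated)
17 | (3Z,10S)-10-ethenyl-3,6,6,10-tetramethyl-1-oxacyclodec-3-en-5-ol, mixture of C5 epimers | C=C[C@]1(C)CCCC(C)(C)C(O)/C=C(C)\CO1 | intermediate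
18 | (3Z,10S)-10-ethenyl-3,6,6,10-tetramethyl-1-oxacyclodec-3-en-5-one | C=C[C@]1(C)CCCC(C)(C)C(=O)/C=C(C)\CO1 | intermediate
19 | (3Z,5R,10S)-10-ethenyl-3,6,6,10-tetramethyl-1-oxacyclodec-3-en-5-ol | C=C[C@]1(C)CCCC(C)(C)[C@H](O)/C=C(C)\CO1 | intermediate
20 | dilithio species of 19 (C9 alkoxide, C1 α-oxyallyl anion) | [Li+].[Li+].C=C[C@]1(C)CCCC(C)(C)[C@H]([O-])/C=C(C)\[CH-]O1 | intermediate (not isolated)
21 | dilithium dialkoxide of 22 | [Li+].[Li+].[O-][C@H]1C/C=C(\C)CCCC(C)(C)[C@H]([O-])/C=C\1C | intermediate (not isolated)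
22 | (1R,2Z,4S,6E)-3,7,11,11-tetramethylcycloundeca-2,6-diene-1,4-diol | O[C@H]1C/C=C(\C)CCCC(C)(C)[C@H](O)/C=C\1C | intermediate
23 | angelic acid, (Z)-2-methylbut-2-enoic acid | C/C=C(/C)C(=O)O | starting material
24 | angelic 2,4,6-trichlorobenzoic anhydride | C/C=C(/C)C(=O)OC(=O)c1c(Cl)cc(Cl)cc1Cl | intermediate (not isolated)
25 | (1S,2Z,4R,9E)-4-hydroxy-2,5,5,9-tetramethylcycloundeca-2,9-dien-1-yl (2Z)-2-methylbut-2-enoate | C/C=C(/C)C(=O)O[C@H]1C/C=C(\C)CCCC(C)(C)[C@H](O)/C=C\1C | intermediate
26 | (1S,2Z,4R,9E)-4-(acetyloxy)-2,5,5,9-tetramethylcycloundeca-2,9-dien-1-yl (2Z)-2-methylbut-2-enoate | C/C=C(/C)C(=O)O[C@H]1C/C=C(\C)CCCC(C)(C)[C@H](OC(C)=O)/C=C\1C | target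

**Step count**
Total: 13 steps. Longest linear sequence: 13 steps (from propargyl alcohol 1; 11 steps from linalool 5).

**Steps most likely to fail**

1. Step 11 (ring-expanding [2,3]-Wittig rearrangement). What may go wrong: the tether may pass through the folded transition state, giving poor E/Z control at the new C3=C4 bond; lithiation may be slow in the dianion; a [1,2]-shift may compete. Fallback (known chemistry only): the order of rearrangement and ring closure is exchanged, so that the eleven-membered ring is closed directly. It leaves the route at the start, where 5 is replaced by its commercial enantiomer (R)-(−)-linalool F1, re-uses 11 and the reagents of steps 1 and 4–8, and comes back at 22.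
 - F1 is O-propargylated (NaH, propargyl bromide) to (3R)-3,7-dimethyl-3-(prop-2-yn-1-yloxy)octa-1,6-diene F2.
 - Selective ozonolysis with NaBH4 work-up, as in step 4, gives (4R)-4-methyl-4-(prop-2-yn-1-yloxy)hex-5-en-1-ol F3.
 - The open-chain [2,3]-Wittig rearrangement of this allyl propargyl ether (n-BuLi, 3 equiv, THF, −78 °C) should give (4E,7S)-4-methylnon-4-en-8-yne-1,7-diol F4. With the alkynyl group exo in the open-chain envelope the sense of C4→C1 transfer is opposite to that of the bridged transition state of step 11, hence the use of F1. Open-chain linalyl ethers are expected to show only modest E/Z preference, so F4 has to be separated from its olefin isomer (4Z,7R)-4-methylnon-4-en-8-yne-1,7-diol F5.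
 - The Cu-catalysed carbomagnesiation/iodination of step 1 converts the free propargylic alcohol of F4 into (4E,7S,8Z)-9-iodo-4,8-dimethylnona-4,8-diene-1,7-diol F6.
 - Selective tosylation of the primary hydroxyl gives (4E,7S,8Z)-7-hydroxy-9-iodo-4,8-dimethylnona-4,8-dien-1-yl 4-methylbenzenesulfonate F7.
 - Alkylation with excess 12 gives (6E,9S,10Z)-9-hydroxy-11-iodo-2,2,6,10-tetramethylundeca-6,10-dienenitrile F8, and DIBAL-H gives (6E,9S,10Z)-9-hydroxy-11-iodo-2,2,6,10-tetramethylundeca-6,10-dienal F9.
 - Nozaki–Hiyama–Kishi cyclisation of F9 at C9–C10 gives 22 together with its C9 epimer (1S,2Z,4S,6E)-3,7,11,11-tetramethylcycloundeca-2,6-diene-1,4-diol F10, which is separated.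

2. Step 8 (Nozaki–Hiyama–Kishi closure of the ten-membered ring). What may go wrong: slow medium-ring closure, so that intermolecular coupling and reductive loss of iodine take over. Fallback: the ring is closed at the ketone oxidation level by a Ni/Zr-mediated reductive acyl–alkenyl coupling. It sets out from 15 and comes back at 18, so step 9 is not needed. Pinnick oxidation of 15 gives (6S)-6-{[(Z)-3-iodo-2-methylprop-2-en-1-yl]oxy}-2,2,6-trimethyloct-7-enoic acid F11. 2,2′-Dipyridyl disulfide/PPh3 converts it into the S-(pyridin-2-yl) thioester F12. NiBr2(dtbbpy) (cat.), Cp2ZrCl2 and Zn in DMI at high dilution then couple the alkenyl iodide with the thioester to give enone 18.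

3. Step 10 (CBS reduction). What may go wrong: poor or reversed facial discrimination between the quaternary C8 and the alkenyl C10, giving the 9S alcohol or a mixture. Fallback: the C9 configuration is set in the C–C bond-forming ring closure itself. It sets out from 15 and comes back at 19. A catalytic asymmetric Nozaki–Hiyama–Kishi cyclisation (CrCl2 cat., chiral sulfonamide ligand, NiCl2 cat., Mn, Cp2ZrCl2, MeCN) converts 15 directly into 19, with the ligand enantiomer chosen for 9R. No new compound is made.

**Further compounds**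
F1 | step 11 | (R)-(−)-linalool, (3R)-3,7-dimethylocta-1,6-dien-3-ol | C=C[C@](C)(O)CCC=C(C)C
F2 | step 11 | (3R)-3,7-dimethyl-3-(prop-2-yn-1-yloxy)octa-1,6-diene | C=C[C@](C)(OCC#C)CCC=C(C)C
F3 | step 11 | (4R)-4-methyl-4-(prop-2-yn-1-yloxy)hex-5-en-1-ol | C=C[C@](C)(OCC#C)CCCO
F4 | step 11 | (4E,7S)-4-methylnon-4-en-8-yne-1,7-diol | C#C[C@@H](O)C/C=C(\C)CCCO
F5 | step 11 | (4Z,7R)-4-methylnon-4-en-8-yne-1,7-diol | C#C[C@H](O)C/C=C(/C)CCCO
F6 | step 11 | (4E,7S,8Z)-9-iodo-4,8-dimethylnona-4,8-diene-1,7-diol | I/C=C(C)\[C@@H](O)C/C=C(\C)CCCO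
F7 | step 11 | (4E,7S,8Z)-7-hydroxy-9-iodo-4,8-dimethylnona-4,8-dien-1-yl 4-methylbenzenesulfonate | I/C=C(C)\[C@@H](O)C/C=C(\C)CCCOS(=O)(=O)c1ccc(C)cc1
F8 | step 11 | (6E,9S,10Z)-9-hydroxy-11-iodo-2,2,6,10-tetramethylundeca-6,10-dienenitrile | I/C=C(C)\[C@@H](O)C/C=C(\C)CCCC(C)(C)C#N
F9 | step 11 | (6E,9S,10Z)-9-hydroxy-11-iodo-2,2,6,10-tetramethylundeca-6,10-dienal | I/C=C(C)\[C@@H](O)C/C=C(\C)CCCC(C)(C)C=O
F10 | step 11 | (1S,2Z,4S,6E)-3,7,11,11-tetramethylcycloundeca-2,6-diene-1,4-diol | O[C@H]1C/C=C(\C)CCCC(C)(C)[C@@H](O)/C=C\1C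
F11 | step 8 | (6S)-6-{[(Z)-3-iodo-2-methylprop-2-en-1-yl]oxy}-2,2,6-trimethyloct-7-enoic acid | C=C[C@@](C)(OC/C(C)=C\I)CCCC(C)(C)C(=O)O
F12 | step 8 | S-(pyridin-2-yl) (6S)-6-{[(Z)-3-iodo-2-methylprop-2-en-1-yl]oxy}-2,2,6-trimethyloct-7-enethioate | C=C[C@@](C)(OC/C(C)=C\I)CCCC(C)(C)C(=O)Sc1ccccn1
F0 | step 10 | none | none
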